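**Retrosynthetic overview**
- The acrylic acid comes from a C1 malonate (deallylation, decarboxylative Mannich methylenation); C3–OH from a catalyst-controlled ketone reduction; 11-OAc/12-OH from the (E)-C11=C12 alkene by asymmetric epoxidation and inverting hydrolysis at C12.
- C1 is set by asymmetric Michael addition of diallyl malonate to a 14-membered (E)-enone; that carbocycle (second ring) is closed by enone-forming ring-closing metathesis of a vinyl ketone with a prenyl terminus.
- The vinyl ketone comes from a vinyl group (Wacker oxidation, α-methylenation); C9–C10 comes from allylic metalation of an isopropenyl group and alkylation with geranyl bromide.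
- Key step and first ring: the oxolane C7–O bond, made by a new ligand-controlled oxidative cycloetherification of (R)-linalool that sets C7 and delivers the isopropenyl handle. Ring order: oxolane, then the 14-membered carbocycle.

Assumption: macrocycles are named with cembrane numbering (C1 carries the C15–C17 acrylate, ring atoms C2–C14 run through C3(OH), C4, C7, C8, C11, C12; C18/C19/C20 sit on C4/C8/C12), and each chiral ligand antipode used is the one expected to give the stated face selectivity, to be confirmed on a model substrate.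

**Step 1**
Reactants: 1 (R)-(−)-linalool
Product: 2 (2R,5S)-2-ethenyl-2-methyl-5-(prop-1-en-2-yl)oxolane
Conditions: Pd(OCOCF3)2 (5 mol %), t-Bu-PyOx (7.5 mol %; enantiomer chosen for the configuration of 2), Na2CO3, 3 Å MS, O2 (1 atm), toluene, 50 °C
Reagents that add atoms: none
Why: Proposed new method: a ligand-controlled diastereoselective aerobic oxa-Wacker (dehydrogenative 5-exo cycloetherification) of a tertiary bis-homoallylic alcohol, in which the divalent-palladium alkoxide adds syn across the trisubstituted alkene on the face chosen by the oxazoline tert-butyl group (Si face at C6 of linalool, setting C7 as S and cis to the vinyl-bearing C4, which is too remote to interfere), the tertiary alkylpalladium then loses a β-hydrogen from either equivalent methyl group to give the isopropenyl unit, and O2 reoxidises the metal; the closest known reaction type is the enantioselective aerobic Wacker-type cyclisation of alkenyl phenols and alkenyl sulfonamides with sparteine- or PyOx-ligated palladium trifluoroacetate.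

**Step 2**
Reactants: 2 (2R,5S)-2-ethenyl-2-methyl-5-(prop-1-en-2-yl)oxolane; 3 geranyl bromide
Product: 5 (2R,5S)-5-[(5E)-6,10-dimethylundeca-1,5,9-trien-2-yl]-2-ethenyl-2-methyloxolane, via allylpotassium 4 (not isolated)
Conditions: n-BuLi, KOt-Bu, THF/hexane, −78 to −50 °C; then 3, −78 °C to rt
Reagents that add atoms: none
Why: Schlosser-base allylic metalation takes place at the isopropenyl methyl group (the vinyl group has no allylic hydrogen) and the symmetrical 2-substituted allyl anion 4 is alkylated at the primary carbon of the allylic bromide (SN2 allyl–allyl coupling, as in the classical limonene/prenyl halide coupling), which forms C9–C10, keeps the 8(19)-methylene and the E-alkene of 3, and creates no stereocentre.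

**Step 3**
Reactants: 5 (2R,5S)-5-[(5E)-6,10-dimethylundeca-1,5,9-trien-2-yl]-2-ethenyl-2-methyloxolane
Product: 6 1-[(2R,5S)-5-[(5E)-6,10-dimethylundeca-1,5,9-trien-2-yl]-2-methyloxolan-2-yl]ethan-1-one
Conditions: PdCl2(Quinox) (5 mol %; Quinox = 2-(4,5-dihydrooxazol-2-yl)quinoline), AgSbF6 (12.5 mol %), aq. t-BuOOH, CH2Cl2, 0 °C to rt
Reagents that add atoms: tert-butyl hydroperoxide, CC(C)(C)OO
Why: Catalyst-controlled Tsuji–Wacker oxidation, in which the cationic quinoline–oxazoline palladium/hydroperoxide system gives the Markovnikov methyl ketone even at a monosubstituted alkene next to an allylic ether while the 1,1-disubstituted and trisubstituted alkenes do not react; no stereocentre is touched.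

**Step 4**
Reactants: 6 1-[(2R,5S)-5-[(5E)-6,10-dimethylundeca-1,5,9-trien-2-yl]-2-methyloxolan-2-yl]ethan-1-one
Product: 7 1-[(2R,5S)-5-[(5E)-6,10-dimethylundeca-1,5,9-trien-2-yl]-2-methyloxolan-2-yl]prop-2-en-1-one
Conditions: (CH2O)n, i-Pr2NH·CF3CO2H (1 equiv), CF3CO2H (10 mol %), THF, 65 °C
Reagents that add atoms: formaldehyde (as paraformaldehyde), C=O
Why: Mannich-type α-methylenation (aminomethylation then elimination) of a ketone that has a single enolisable position because C4 is quaternary, giving the vinyl ketone needed for ring closure.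

**Step 5**
Reactants: 7 1-[(2R,5S)-5-[(5E)-6,10-dimethylundeca-1,5,9-trien-2-yl]-2-methyloxolan-2-yl]prop-2-en-1-one
Product: 8 (1E,4R,7S,11E)-4,7-epoxy-15,16,17-trinorcembra-1,8(19),11-trien-3-one
Conditions: RuCl2(H2IMes)(=CH-C6H4-2-O-i-Pr) (second-generation Hoveyda–Grubbs catalyst, 10 mol %), toluene (1 mM), 80 °C
Reagents that add atoms: none
Why: Ring-closing metathesis in which the catalyst initiates at the prenyl terminus, the new alkylidene closes onto the electron-poor vinyl ketone at high dilution to give the 14-membered (E)-enone, and the hindered 1,1-disubstituted and internal trisubstituted alkenes stay out because they could only give more substituted alkenes in small or bridged rings.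

**Step 6**
Reactants: 8 (1E,4R,7S,11E)-4,7-epoxy-15,16,17-trinorcembra-1,8(19),11-trien-3-one; 9 diallyl malonate
Product: 10 diallyl 2-[(1R,4R,7S,11E)-4,7-epoxy-3-oxo-15,16,17-trinorcembra-8(19),11-dien-1-yl]malonate
Conditions: Cu(OTf)2 (10 mol %), t-Bu-box (11 mol %, with the enantiomer chosen for the 1R adduct), i-Pr2NEt (10 mol %), 4 Å MS, CH2Cl2, −20 °C
Reagents that add atoms: none
Why: Chiral Lewis acid-catalysed Michael addition in which the ketone oxygen and the oxolane oxygen chelate divalent copper, holding the enone s-cis inside the bis(oxazoline) pocket, so that the copper-bound malonate adds to the Re face of C1 and sets C1 as R by catalyst control.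

**Step 7**
Reactants: 10 diallyl 2-[(1R,4R,7S,11E)-4,7-epoxy-3-oxo-15,16,17-trinorcembra-8(19),11-dien-1-yl]malonate
Product: 11 diallyl 2-[(1R,4R,7S,11S,12S)-4,7:11,12-diepoxy-3-oxo-15,16,17-trinorcembr-8(19)-en-1-yl]malonate
Conditions: L-fructose-derived Shi ketone (30 mol %), Oxone (2KHSO5·KHSO4·K2SO4), K2CO3, Bu4NHSO4, MeCN/(MeO)2CH2/aq. Na2B4O7–Na2EDTA buffer, 0 °C
Reagents that add atoms: potassium peroxymonosulfate (from Oxone), [K+].[O-]S(=O)(=O)OO
Why: Shi asymmetric epoxidation, in which the chiral dioxirane attacks the electron-rich (E)-trisubstituted alkene through the spiro transition state far faster than the 1,1-disubstituted alkene, the allyl esters or the ketone, the enantiomeric ketone catalyst delivering oxygen to give the (11S,12S)-epoxide.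

**Step 8**
Reactants: 11 diallyl 2-[(1R,4R,7S,11S,12S)-4,7:11,12-diepoxy-3-oxo-15,16,17-trinorcembr-8(19)-en-1-yl]malonate
Product: 12 diallyl 2-[(1R,4R,7S,11S,12R)-4,7-epoxy-11,12-dihydroxy-3-oxo-15,16,17-trinorcembr-8(19)-en-1-yl]malonate
Conditions: 3% aq. HClO4, THF, 0 °C
Reagents that add atoms: water, O
Why: Acid-catalysed epoxide hydrolysis in which water opens the protonated epoxide at the tertiary carbon C12 with inversion while C11 keeps its oxygen and configuration, giving the anti (11S,12R)-diol.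

**Step 9**
Reactants: 12 diallyl 2-[(1R,4R,7S,11S,12R)-4,7-epoxy-11,12-dihydroxy-3-oxo-15,16,17-trinorcembr-8(19)-en-1-yl]malonate
Product: 13 diallyl 2-[(1R,4R,7S,11S,12R)-11-acetoxy-4,7-epoxy-12-hydroxy-3-oxo-15,16,17-trinorcembr-8(19)-en-1-yl]malonate
Conditions: Ac2O, pyridine, DMAP (cat.), CH2Cl2, 0 °C to rt
Reagents that add atoms: acetic anhydride, CC(=O)OC(C)=O
Why: Selective acylation in which only the secondary C11 hydroxyl is acetylated under DMAP catalysis, the tertiary C12 hydroxyl being inert and C3 still being a ketone, so no other hydroxyl competes.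

**Step 10**
Reactants: 13 diallyl 2-[(1R,4R,7S,11S,12R)-11-acetoxy-4,7-epoxy-12-hydroxy-3-oxo-15,16,17-trinorcembr-8(19)-en-1-yl]malonate
Product: 14 diallyl 2-[(1R,3R,4R,7S,11S,12R)-11-acetoxy-4,7-epoxy-3,12-dihydroxy-15,16,17-trinorcembr-8(19)-en-1-yl]malonate
Conditions: (S)-2-methyl-CBS-oxazaborolidine (50 mol %), catecholborane (4 equiv), toluene/CH2Cl2, −78 °C; then MeOH, pH 7 buffer
Reagents that add atoms: none
Why: Corey–Bakshi–Shibata reduction in which the (S)-oxazaborolidine distinguishes the quaternary C4 flank (large) from the C2 methylene (small) and delivers hydride to give the (3R)-alcohol by catalyst control, catecholborane at low temperature leaving the alkene, the acetate and the allyl esters untouched.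

**Step 11**
Reactants: 14 diallyl 2-[(1R,3R,4R,7S,11S,12R)-11-acetoxy-4,7-epoxy-3,12-dihydroxy-15,16,17-trinorcembr-8(19)-en-1-yl]malonate
Product: 16 target, via malonic acid 15 (not isolated)
Conditions: Pd(PPh3)4 (5 mol %), Et2NH (5 equiv), THF, rt; then 37% aq. CH2O, 60 °C; work-up at pH 4 (NaH2PO4)
Reagents that add atoms: formaldehyde, C=O
Why: Zerovalent-palladium-catalysed deallylation with diethylamine as allyl acceptor gives malonic acid 15, which undergoes decarboxylative Mannich methylenation (Knoevenagel–Doebner type) with formaldehyde and the same amine to give the 2-substituted acrylic acid without touching the acetate, the hindered C3 hydroxyl being too encumbered to lactonise.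

**Compound list**
1 | (R)-(−)-linalool [(3R)-3,7-dimethylocta-1,6-dien-3-ol] | CC(C)=CCC[C@@](C)(O)C=C | starting material
2 | (2R,5S)-2-ethenyl-2-methyl-5-(prop-1-en-2-yl)oxolane | CC(=C)[C@@H]1CC[C@@](C)(O1)C=C | intermediate
3 | geranyl bromide [(2E)-1-bromo-3,7-dimethylocta-2,6-diene] | CC(C)=CCC/C(C)=C/CBr | starting material
4 | allylpotassium [2-((2S,5R)-5-ethenyl-5-methyloxolan-2-yl)prop-2-en-1-yl]potassium | [K]CC(=C)[C@@H]1CC[C@@](C)(O1)C=C | intermediate
5 | (2R,5S)-5-[(5E)-6,10-dimethylundeca-1,5,9-trien-2-yl]-2-ethenyl-2-methyloxolane | CC(C)=CCC/C(C)=C/CCC(=C)[C@@H]1CC[C@@](C)(O1)C=C | intermediate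
6 | 1-[(2R,5S)-5-[(5E)-6,10-dimethylundeca-1,5,9-trien-2-yl]-2-methyloxolan-2-yl]ethan-1-one | CC(C)=CCC/C(C)=C/CCC(=C)[C@@H]1CC[C@@](C)(O1)C(C)=O | intermediate
7 | 1-[(2R,5S)-5-[(5E)-6,10-dimethylundeca-1,5,9-trien-2-yl]-2-methyloxolan-2-yl]prop-2-en-1-one | CC(C)=CCC/C(C)=C/CCC(=C)[C@@H]1CC[C@@](C)(O1)C(=O)C=C | intermediate
8 | (1E,4R,7S,11E)-4,7-epoxy-15,16,17-trinorcembra-1,8(19),11-trien-3-one | O=C1/C=C/CC/C(C)=C/CCC(=C)[C@@H]2CC[C@@]1(C)O2 | intermediate
9 | diallyl malonate | C=CCOC(=O)CC(=O)OCC=C | starting material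
10 | diallyl 2-[(1R,4R,7S,11E)-4,7-epoxy-3-oxo-15,16,17-trinorcembra-8(19),11-dien-1-yl]malonate | C=CCOC(=O)C(C(=O)OCC=C)[C@@H]1CC/C(C)=C/CCC(=C)[C@@H]2CC[C@@](C)(O2)C(=O)C1 | intermediate
11 | diallyl 2-[(1R,4R,7S,11S,12S)-4,7:11,12-diepoxy-3-oxo-15,16,17-trinorcembr-8(19)-en-1-yl]malonate | C=CCOC(=O)C(C(=O)OCC=C)[C@@H]1CC[C@]3(C)O[C@H]3CCC(=C)[C@@H]2CC[C@@](C)(O2)C(=O)C1 | intermediate
12 | diallyl 2-[(1R,4R,7S,11S,12R)-4,7-epoxy-11,12-dihydroxy-3-oxo-15,16,17-trinorcembr-8(19)-en-1-yl]malonate | C=CCOC(=O)C(C(=O)OCC=C)[C@@H]1CC[C@@](C)(O)[C@@H](O)CCC(=C)[C@@H]2CC[C@@](C)(O2)C(=O)C1 | intermediate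
13 | diallyl 2-[(1R,4R,7S,11S,12R)-11-acetoxy-4,7-epoxy-12-hydroxy-3-oxo-15,16,17-trinorcembr-8(19)-en-1-yl]malonate | C=CCOC(=O)C(C(=O)OCC=C)[C@@H]1CC[C@@](C)(O)[C@@H](OC(C)=O)CCC(=C)[C@@H]2CC[C@@](C)(O2)C(=O)C1 | intermediate
14 | diallyl 2-[(1R,3R,4R,7S,11S,12R)-11-acetoxy-4,7-epoxy-3,12-dihydroxy-15,16,17-trinorcembr-8(19)-en-1-yl]malonate | C=CCOC(=O)C(C(=O)OCC=C)[C@@H]1CC[C@@](C)(O)[C@@H](OC(C)=O)CCC(=C)[C@@H]2CC[C@@](C)(O2)[C@H](O)C1 | intermediate
15 | malonic acid 2-[(1R,3R,4R,7S,11S,12R)-11-acetoxy-4,7-epoxy-3,12-dihydroxy-15,16,17-trinorcembr-8(19)-en-1-yl]propanedioic acid | OC(=O)C(C(=O)O)[C@@H]1CC[C@@](C)(O)[C@@H](OC(C)=O)CCC(=C)[C@@H]2CC[C@@](C)(O2)[C@H](O)C1 | intermediate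
16 | (1R,3R,4R,7S,11S,12R)-11-acetoxy-4,7-epoxy-3,12-dihydroxycembra-8(19),15(17)-dien-16-oic acid | C=C(C(=O)O)[C@@H]1CC[C@@](C)(O)[C@@H](OC(C)=O)CCC(=C)[C@@H]2CC[C@@](C)(O2)[C@H](O)C1 | target

**Step count**
Total steps: 11. Longest linear sequence: 11 steps (1 to 16); 3 and 9 are bought.

**Steps most likely to fail**

Step 1 (the new cycloetherification). The risks are poor cis/trans control by the ligand and side reactions at the vinyl carbinol. The fallback uses known chemistry, sets out from 1 and comes back at 2. Shi epoxidation of the trisubstituted alkene of 1 with the D-fructose-derived ketone and KHSO5 gives (3R,6R)-6,7-epoxylinalool F1. Camphorsulfonic acid in CH2Cl2 cyclises it by 5-exo opening with inversion at C6 to cis-furanoid linalool oxide F2. Dehydration of the tertiary alcohol with Burgess reagent (toluene, 50 °C) gives 2.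

Step 2 (allylic metalation and coupling). The risks are competing deprotonation at the allylic C7–H next to the ring oxygen (ring cleavage or rearrangement) and SN2′ coupling. The fallback reverses the polarity, sets out from 2 and comes back at 5. Ene-type chlorination of the isopropenyl group with Ca(OCl)2 and solid CO2 in CH2Cl2/H2O gives allylic chloride F3, whose two allyl termini are equivalent. Geranyl phenyl sulfone F4, made from 3 and PhSO2Na in DMF, is lithiated (n-BuLi, THF, −78 °C) and alkylated with F3 to give sulfone F5. Reductive desulfonylation with PdCl2(dppp) and LiBHEt3 gives 5.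

Step 6 (asymmetric Michael addition on the macrocyclic enone). The risks are low reactivity of the hindered enone and facial control that the ring conformation may override. The fallback changes the C15 unit to an alkyne, sets out from 8 and comes back at 16. Rhodium-catalysed asymmetric conjugate alkynylation with (triisopropylsilyl)acetylene ([Rh(OAc)(C2H4)2]2, DTBM-segphos antipode for Re-face delivery, dioxane, 80 °C) gives alkynyl ketone F6. The operations of steps 7 to 10, applied unchanged, give epoxide F7, diol F8, acetate F9 and alcohol F10. Bu4NF buffered with AcOH gives terminal alkyne F11. Markovnikov hydrocarboxylation (Pd(OAc)2, Xantphos, HCO2H, cat. Ac2O, toluene, 80 °C) then gives 16.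

Further compounds
F1 | step 1 | (3R,6R)-6,7-epoxy-3,7-dimethyloct-1-en-3-ol | CC1(C)O[C@@H]1CC[C@@](C)(O)C=C
F2 | step 1 | 2-[(2S,5R)-5-ethenyl-5-methyloxolan-2-yl]propan-2-ol | CC(C)(O)[C@@H]1CC[C@@](C)(O1)C=C
F3 | step 2 | (2R,5S)-5-(3-chloroprop-1-en-2-yl)-2-ethenyl-2-methyloxolane | ClCC(=C)[C@@H]1CC[C@@](C)(O1)C=C
F4 | step 2 | [(2E)-3,7-dimethylocta-2,6-dien-1-yl]sulfonylbenzene | CC(C)=CCC/C(C)=C/CS(=O)(=O)c1ccccc1
F5 | step 2 | (2R,5S)-5-[(5E)-4-(benzenesulfonyl)-6,10-dimethylundeca-1,5,9-trien-2-yl]-2-ethenyl-2-methyloxolane (both C4′ epimers) | CC(C)=CCC/C(C)=C/C(CC(=C)[C@@H]1CC[C@@](C)(O1)C=C)S(=O)(=O)c1ccccc1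
F6 | step 6 | (1R,4R,7S,11E)-4,7-epoxy-1-[(triisopropylsilyl)ethynyl]-15,16,17-trinorcembra-8(19),11-dien-3-one | CC(C)[Si](C(C)C)(C(C)C)C#C[C@@H]1CC/C(C)=C/CCC(=C)[C@@H]2CC[C@@](C)(O2)C(=O)C1
F7 | step 6 | (1R,4R,7S,11S,12S)-4,7:11,12-diepoxy-1-[(triisopropylsilyl)ethynyl]-15,16,17-trinorcembr-8(19)-en-3-one | CC(C)[Si](C(C)C)(C(C)C)C#C[C@@H]1CC[C@]3(C)O[C@H]3CCC(=C)[C@@H]2CC[C@@](C)(O2)C(=O)C1
F8 | step 6 | (1R,4R,7S,11S,12R)-4,7-epoxy-11,12-dihydroxy-1-[(triisopropylsilyl)ethynyl]-15,16,17-trinorcembr-8(19)-en-3-one | CC(C)[Si](C(C)C)(C(C)C)C#C[C@@H]1CC[C@@](C)(O)[C@@H](O)CCC(=C)[C@@H]2CC[C@@](C)(O2)C(=O)C1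
F9 | step 6 | (1R,4R,7S,11S,12R)-11-acetoxy-4,7-epoxy-12-hydroxy-1-[(triisopropylsilyl)ethynyl]-15,16,17-trinorcembr-8(19)-en-3-one | CC(C)[Si](C(C)C)(C(C)C)C#C[C@@H]1CC[C@@](C)(O)[C@@H](OC(C)=O)CCC(=C)[C@@H]2CC[C@@](C)(O2)C(=O)C1
F10 | step 6 | (1R,3R,4R,7S,11S,12R)-11-acetoxy-4,7-epoxy-1-[(triisopropylsilyl)ethynyl]-15,16,17-trinorcembr-8(19)-ene-3,12-diol | CC(C)[Si](C(C)C)(C(C)C)C#C[C@@H]1CC[C@@](C)(O)[C@@H](OC(C)=O)CCC(=C)[C@@H]2CC[C@@](C)(O2)[C@H](O)C1
F11 | step 6 | (1R,3R,4R,7S,11S,12R)-11-acetoxy-4,7-epoxy-1-ethynyl-15,16,17-trinorcembr-8(19)-ene-3,12-diol | C#C[C@@H]1CC[C@@](C)(O)[C@@H](OC(C)=O)CCC(=C)[C@@H]2CC[C@@](C)(O2)[C@H](O)C1
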